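Locants: rings A/B are the hydroxylated decalin (labdane numbering C-1 to C-10, side-chain CH2 = C-11, vinylic CH = C-12); rings C/D are the second decalin with primed naphthalene locants (C-1′ carries the exocyclic alkene, C-4a′ the angular methyl, C-7′ the tertiary OH, C-8′ the secondary methyl, C-8a′ the ring-fusion H; ring D holds C-5′ to C-8′); β is the face of the 4a′-methyl group.
Cuts: the C-7′ and C-8′ methyl groups are removed first (MeLi on a C-7′ enone, enolate methylation); the enone goes back by 1,3-carbonyl transposition to a C-5′ ketone; the ring-fusion bond C-4a′–C-8a′ and the C-6′–C-7′ bond are then cut together (Michael/aldol retron); two Wittig cuts (C-8′=C-8a′, C-12=C-1′) lead to a C-12 aldehyde made from (+)-sclareolide.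
Enabling feature: in ring D the carbinol carbon C-7′ and the quaternary fusion carbon C-4a′ are joined through C-5′–C-6′, and the fusion CH C-8a′ is allylic to the exocyclic C-1′=C-12 alkene; a ketone placed for a time on C-5′ makes C-4a′ and C-6′ the two nucleophilic carbons of one unit, and a 2,4-dienal makes C-8a′ (β-carbon) and C-7′ (formyl carbon) the two electrophilic carbons of the other.
Forward order: rings A/B come from sclareolide; the chain is joined at C-12; rings C and D close in one operation (ring C by Michael addition, then ring D by aldol condensation); the C-5′ oxygen is removed by epoxidation and Wharton transposition, which leaves oxygen on C-7′; the two methyl groups follow.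
Stereochemistry: C-5, C-9, C-10 from sclareolide; C-3 by a cytochrome P450 monooxygenase; C-8 by hydrogenation from the α-face; the E alkene by a stabilised ylide; C-8a′ by the prolinol catalyst and C-4a′ by the cyclic transition state (cis fusion); C-8′ by equilibration; C-7′ by axial addition of the methyl nucleophile.

Key step: step 14

Remark: TBS = tert-butyldimethylsilyl; Dec = the decalin unit (3S,5R,8S,9S,10R)-3-(TBS-oxy)-4,4,8,10-tetramethyldecalin-9-yl (labdane locants), bonded through C-9 to C-11.
Remark: the methyl-bearing carbon of the citronellene starting material becomes C-4a′ and is made planar in step 14, so either enantiomer would serve; the (R)-form is drawn.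
Remark: the (S)-prolinol catalyst in step 14 is chosen on the usual face-shielding model for E-iminium ions; the (R)-catalyst would be used if the sense proved to be the reverse.

Step 1
Reactants: 1 (+)-sclareolide
Product: 2 (3S)-3-hydroxysclareolide (3β-OH)
Conditions: engineered cytochrome P450 BM3 monooxygenase (3-hydroxylating variant, cell lysate), NADP+ (cat.), glucose, glucose dehydrogenase, air, phosphate buffer pH 8, 25 °C
Reagents that add atoms: dioxygen, O=O
Why: Enzymatic C–H hydroxylation by a cytochrome P450 monooxygenase: the active site holds ring A over the haem so that oxygen is inserted into the equatorial C-3–H bond with retention, which should give the 3β (3S) alcohol, a site that chemical oxidants (which attack C-2) do not select.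

Step 2
Reactants: 2 (3S)-3-hydroxysclareolide
Product: 3 (3S)-3-(TBS-oxy)sclareolide
Conditions: TBSCl, imidazole, DMF, 20 °C
Reagents that add atoms: tert-butyldimethylsilyl chloride, CC(C)(C)[Si](C)(C)Cl
Why: Silyl ether protection of the secondary alcohol, which should last until step 21 and touches no stereocentre.

Step 3
Reactants: 3 (3S)-3-(TBS-oxy)sclareolide
Product: 4 hydroxy Weinreb amide (8α-OH free)
Conditions: MeNH(OMe)·HCl, i-PrMgCl, THF, −20 to 0 °C
Reagents that add atoms: N,O-dimethylhydroxylamine hydrochloride, Cl.CNOC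
Why: Aminolysis of the lactone by the chloromagnesium amide (Weinreb amide formation) opens the ring at the acyl carbon, so C-8 and C-9 are not touched and the tertiary 8α-OH is set free.

Step 4
Reactants: 4 hydroxy Weinreb amide
Product: 5 8(17)-ene Weinreb amide (exocyclic methylene at C-8)
Conditions: SOCl2, pyridine, CH2Cl2, −78 °C
Reagents that add atoms: none
Why: Dehydration of the tertiary alcohol through its chlorosulfite (E2-type elimination) should give mainly the exocyclic alkene, and any endocyclic 7-ene formed beside it is reduced to the same product in step 5.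

Step 5
Reactants: 5 8(17)-ene Weinreb amide
Product: 6 (8S)-Weinreb amide (8β-methyl; 8α-H)
Conditions: H2 (1 atm), PtO2, EtOAc, 20 °C
Reagents that add atoms: none
Why: Heterogeneous catalytic hydrogenation: the β-face is blocked by the axial C-10 methyl group, so hydrogen should add to C-8 from the α-face and leave the C-8 methyl group axial (8S), as in the target.

Step 6
Reactants: 6 (8S)-Weinreb amide
Product: 7 aldehyde Dec–CH2–CHO
Conditions: LiAlH4, THF, −40 to 0 °C; then H2O
Reagents that add atoms: none
Why: Hydride reduction of the N-methoxy-N-methylamide stops at the chelated tetrahedral intermediate, which gives the aldehyde on hydrolysis (Weinreb aldehyde synthesis); C-9 is not α to the carbonyl and cannot epimerise.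

Step 7
Reactants: 8 (R)-β-citronellene
Product: 10 (4R)-4-methylhex-5-en-1-ol, via aldehyde 9 (not isolated)
Conditions: O3 (1.0 equiv), CH2Cl2/MeOH, −78 °C; then NaBH4, −78 to 20 °C
Reagents that add atoms: ozone, [O-][O+]=O
Why: Ozonolysis with reductive work-up: the electron-rich trisubstituted alkene is cleaved much faster than the vinyl group, and NaBH4 reduces the aldehyde to the primary alcohol.

Step 8
Reactants: 10 (4R)-4-methylhex-5-en-1-ol
Product: 11 (3R)-6-iodo-3-methylhex-1-ene
Conditions: I2, PPh3, imidazole, CH2Cl2, 0 to 20 °C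
Reagents that add atoms: iodine, II
Why: Appel-type iodination: the alkoxyphosphonium ion is displaced by iodide in an SN2 reaction at the primary carbon.

Step 9
Reactants: 11 (3R)-6-iodo-3-methylhex-1-ene
Product: 12 [(4R)-4-methylhex-5-en-1-yl]triphenylphosphonium iodide
Conditions: PPh3, MeCN, 82 °C
Reagents that add atoms: triphenylphosphine, c1ccc(cc1)P(c1ccccc1)c1ccccc1
Why: SN2 quaternisation of the phosphine by the primary iodide.

Step 10
Reactants: 12 phosphonium iodide
Product: 14 formyl ylide (6R)-6-methyl-2-(triphenylphosphoranylidene)oct-7-enal, via alkylidene phosphorane 13 (not isolated)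
Conditions: n-BuLi, THF, −78 °C; then HCO2Et, −78 to 20 °C
Reagents that add atoms: ethyl formate, CCOC=O
Why: Deprotonation gives the non-stabilised ylide, which is C-formylated by ethyl formate (acylation of a phosphorus ylide), and the ethoxide set free deprotonates the acylphosphonium ion to the stabilised ylide.

Step 11
Reactants: 7 aldehyde Dec–CH2–CHO; 14 formyl ylide
Product: 15 (2E)-4-Dec-2-[(4R)-4-methylhex-5-en-1-yl]but-2-enal
Conditions: toluene, 90 °C
Reagents that add atoms: none
Why: Wittig reaction of a stabilised α-formyl ylide: reversible addition should favour the oxaphosphetane with CHO and the decalinylmethyl group trans, which sets the E geometry of the future C-12=C-1′ alkene.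

Step 12
Reactants: 15 (E)-enal
Product: 16 keto enal (2E)-4-Dec-2-[(4R)-4-methyl-5-oxohexyl]but-2-enal
Conditions: PdCl2 (10 mol %), CuCl, O2 (1 atm), DMF/H2O 7:1, 20 °C
Reagents that add atoms: water, O
Why: Palladium-catalysed aerobic oxidation of the terminal alkene to a methyl ketone (Markovnikov hydroxypalladation, then β-hydride elimination); the conjugated trisubstituted alkene should not react, and the new ketone is the temporary activating group at C-5′.

Step 13
Reactants: 16 keto enal; 17 (triphenylphosphoranylidene)acetaldehyde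
Product: 18 keto dienal (2E,4E)-6-Dec-4-[(4R)-4-methyl-5-oxohexyl]hexa-2,4-dienal
Conditions: toluene, 80 °C (17: 1.1 equiv)
Reagents that add atoms: none
Why: Wittig reaction with the stabilised formylmethylene ylide: an E-selective two-carbon homologation of the aldehyde, in which the methyl ketone should not react.

Step 14
Reactants: 18 keto dienal
Product: 21 cis-fused bicyclic enone (5′-oxo-6′-ene; 4a′β-methyl; 8a′β-H), via keto aldehyde 19 (not isolated), via ketol 20 (not isolated)
Conditions: (S)-α,α-diphenylprolinol trimethylsilyl ether (20 mol %), (PhO)2PO2H (20 mol %), toluene, 0.02 M, 40 °C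
Reagents that add atoms: none
Why: Proposed new method: the amine condenses with the formyl group to an E-configured, s-trans dienyl iminium ion, the phosphoric acid enolises the methyl ketone towards its more substituted carbon C-4a′, and this enol adds to the iminium β-carbon C-8a′; hydrolysis of the resulting enamine gives keto aldehyde 19, the methyl carbon C-6′ (as enol or enamine) then adds to the formyl carbon C-7′ (ketol 20), and loss of water gives enone 21. The closest known reaction type is the amine-catalysed Michael/aldol condensation of β-keto esters with enals to cyclohexenones, together with acid-catalysed enol Michael additions of α-branched ketones; here both are run intramolecularly with a simple ketone. Ring C closes 6-exo-trig (C-4a′ on C-8a′) and ring D closes 6-(enolendo)-exo-trig (C-6′ on C-7′). C-8a′ is set by the catalyst, whose diphenyl(silyloxy)methyl group covers one face of the iminium ion so that the enol adds to the other face; C-4a′ follows from the chair-like transition state, in which attack on the s-trans diene leaves the C-8a′ hydrogen in the plane of the exocyclic alkene and the aldehyde arm axial, while the larger enol arm sits equatorial and synclinal to it, which should give the cis ring fusion. The step needs 1,4- and not 1,6-addition and reaction through the more substituted enol: the δ-carbon C-12 carries the bulky decalinylmethyl group and could only close 6-endo, and C-6′ could reach C-8a′ only through an eight-membered ring.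

Step 15
Reactants: 21 cis-fused bicyclic enone
Product: 22 epoxy ketone (6′β,7′β-epoxy-5′-ketone)
Conditions: 30% aq. H2O2, NaOH, MeOH, 0 °C
Reagents that add atoms: hydrogen peroxide, OO
Why: Nucleophilic (Weitz–Scheffer) epoxidation of the enone: hydroperoxide should add axially to C-7′ from the β-face, and the epoxide configuration is of no consequence because C-6′ and C-7′ lose it again in steps 16 and 17.

Step 16
Reactants: 22 epoxy ketone
Product: 23 allylic alcohol (5′-en-7′β-ol)
Conditions: N2H4·H2O, AcOH (cat.), MeOH, 20 °C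
Reagents that add atoms: none
Why: Wharton transposition: the epoxy hydrazone opens to a vinyl diazene that loses N2, so the oxygen of the temporary C-5′ ketone is removed, the alkene moves to C-5′=C-6′ and the epoxide oxygen stays on C-7′.

Step 17
Reactants: 23 allylic alcohol
Product: 24 enone (7′-oxo-5′-ene)
Conditions: MnO2, CH2Cl2, 20 °C
Reagents that add atoms: none
Why: Oxidation of the allylic alcohol by MnO2 to the conjugated enone; the only other oxygen function is the silyl ether.

Step 18
Reactants: 24 enone (7′-oxo-5′-ene)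
Product: 25 methylated enone (8′β-methyl-7′-oxo-5′-ene)
Conditions: LiN(i-Pr)2, THF, −78 °C; MeI, −78 to 0 °C; then DBU, CH2Cl2, 20 °C
Reagents that add atoms: iodomethane, CI
Why: Enolate alkylation: the base removes a C-8′ proton (the only enolisable position, since C-4a′ is quaternary), MeI alkylates the cross-conjugated enolate, and DBU then equilibrates C-8′ to the equatorial β-methyl epimer, because the α-epimer would hold its methyl group 1,3-diaxial to C-4′.

Step 19
Reactants: 25 methylated enone
Product: 26 tertiary allylic alcohol (7′α-hydroxy-7′β,8′β-dimethyl-5′-ene)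
Conditions: MeLi, CeCl3, THF, −78 °C
Reagents that add atoms: methyllithium, [Li]C
Why: 1,2-Addition of the methylcerium reagent to the enone carbonyl (cerium suppresses enolisation): axial attack on the half-chair from the β-face, anti to the axial C-8′–H, should put the new methyl group axial (β) and the hydroxyl equatorial (α), the C-7′ configuration of the target.

Step 20
Reactants: 26 tertiary allylic alcohol
Product: 27 3-O-TBS ether of the target
Conditions: H2 (1 atm), RhCl(PPh3)3 (10 mol %), benzene, 20 °C
Reagents that add atoms: none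
Why: Homogeneous hydrogenation with RhCl(PPh3)3, which should reduce the cis-disubstituted C-5′=C-6′ alkene and leave the trisubstituted exocyclic C-12=C-1′ alkene; no stereocentre is formed.

Step 21
Reactants: 27 3-O-TBS ether of the target
Product: 28 target
Conditions: Bu4NF, THF, 50 °C
Reagents that add atoms: none
Why: Fluoride-induced cleavage of the silyl ether frees the C-3 alcohol without affecting the tertiary C-7′ alcohol or the alkene.

Compound list
1 | (+)-sclareolide | O=C1C[C@H]2[C@@](O1)(C)CC[C@H]3C(C)(C)CCC[C@]23C | starting material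
2 | (3S)-3-hydroxysclareolide (3β-OH on ring A) | O=C1C[C@H]2[C@@](O1)(C)CC[C@H]3C(C)(C)[C@@H](O)CC[C@]23C | intermediate
3 | (3S)-3-(TBS-oxy)sclareolide | O=C1C[C@H]2[C@@](O1)(C)CC[C@H]3C(C)(C)[C@@H](O[Si](C)(C)C(C)(C)C)CC[C@]23C | intermediate
4 | (3S)-3-(TBS-oxy)-8α-hydroxy-N-methoxy-N-methyl-13,14,15,16-tetranorlabdan-12-amide | CON(C)C(=O)C[C@H]1[C@@](O)(C)CC[C@H]2C(C)(C)[C@@H](O[Si](C)(C)C(C)(C)C)CC[C@]12C | intermediate
5 | (3S)-3-(TBS-oxy)-N-methoxy-N-methyl-13,14,15,16-tetranorlabd-8(17)-en-12-amide | CON(C)C(=O)C[C@H]1C(=C)CC[C@H]2C(C)(C)[C@@H](O[Si](C)(C)C(C)(C)C)CC[C@]12C | intermediate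
6 | (3S,5R,8S,9S,10R)-3-(TBS-oxy)-N-methoxy-N-methyl-13,14,15,16-tetranorlabdan-12-amide (8β-methyl) | CON(C)C(=O)C[C@H]1[C@@H](C)CC[C@H]2C(C)(C)[C@@H](O[Si](C)(C)C(C)(C)C)CC[C@]12C | intermediate
7 | (3S,5R,8S,9S,10R)-3-(TBS-oxy)-13,14,15,16-tetranorlabdan-12-al (Dec–CH2–CHO) | O=CC[C@H]1[C@@H](C)CC[C@H]2C(C)(C)[C@@H](O[Si](C)(C)C(C)(C)C)CC[C@]12C | intermediate
8 | (R)-β-citronellene, (3R)-3,7-dimethylocta-1,6-diene | C=C[C@H](C)CCC=C(C)C | starting material
9 | (4R)-4-methylhex-5-enal | O=CCC[C@@H](C)C=C | intermediate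
10 | (4R)-4-methylhex-5-en-1-ol | OCCC[C@@H](C)C=C | intermediate
11 | (3R)-6-iodo-3-methylhex-1-ene | ICCC[C@@H](C)C=C | intermediate
12 | [(4R)-4-methylhex-5-en-1-yl]triphenylphosphonium iodide | [I-].C=C[C@H](C)CCC[P+](c1ccccc1)(c1ccccc1)c1ccccc1 | intermediate
13 | [(4R)-4-methylhex-5-en-1-ylidene]triphenylphosphorane | C=C[C@H](C)CCC=P(c1ccccc1)(c1ccccc1)c1ccccc1 | intermediate
14 | (6R)-6-methyl-2-(triphenylphosphoranylidene)oct-7-enal | O=CC(CCC[C@@H](C)C=C)=P(c1ccccc1)(c1ccccc1)c1ccccc1 | intermediate
15 | (2E)-4-Dec-2-[(4R)-4-methylhex-5-en-1-yl]but-2-enal | O=C/C(=C/C[C@H]1[C@@H](C)CC[C@H]2C(C)(C)[C@@H](O[Si](C)(C)C(C)(C)C)CC[C@]12C)CCC[C@@H](C)C=C | intermediate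
16 | (2E)-4-Dec-2-[(4R)-4-methyl-5-oxohexyl]but-2-enal | O=C/C(=C/C[C@H]1[C@@H](C)CC[C@H]2C(C)(C)[C@@H](O[Si](C)(C)C(C)(C)C)CC[C@]12C)CCC[C@@H](C)C(C)=O | intermediate
17 | (triphenylphosphoranylidene)acetaldehyde | O=CC=P(c1ccccc1)(c1ccccc1)c1ccccc1 | starting material
18 | (2E,4E)-6-Dec-4-[(4R)-4-methyl-5-oxohexyl]hexa-2,4-dienal | O=C/C=C/C(=C/C[C@H]1[C@@H](C)CC[C@H]2C(C)(C)[C@@H](O[Si](C)(C)C(C)(C)C)CC[C@]12C)CCC[C@@H](C)C(C)=O | intermediate
19 | keto aldehyde with ring C closed: cyclohexane with the (E)-2-Dec-ethylidene group at C-1′, a CH2CHO arm (α) and H (β) at C-8a′, acetyl (α) and methyl (β) at C-4a′ | O=CC[C@H]1/C(=C/C[C@H]2[C@@H](C)CC[C@H]3C(C)(C)[C@@H](O[Si](C)(C)C(C)(C)C)CC[C@]23C)CCC[C@@]1(C)C(C)=O | intermediate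
20 | ketol: cis-fused rings C/D, 5′-oxo, 7′β-hydroxy, 4a′β-methyl, 8a′β-H, 1′-[(E)-2-Dec-ethylidene] | C1[C@H]2/C(=C/C[C@H]3[C@@H](C)CC[C@H]4C(C)(C)[C@@H](O[Si](C)(C)C(C)(C)C)CC[C@]34C)CCC[C@@]2(C)C(=O)C[C@@H]1O | intermediate
21 | cis-fused bicyclic enone: 5′-oxo-6′-ene, 4a′β-methyl, 8a′β-H, 1′-[(E)-2-Dec-ethylidene] | C1[C@H]2/C(=C/C[C@H]3[C@@H](C)CC[C@H]4C(C)(C)[C@@H](O[Si](C)(C)C(C)(C)C)CC[C@]34C)CCC[C@@]2(C)C(=O)C=C1 | intermediate
22 | epoxy ketone: 6′β,7′β-epoxy-5′-oxo derivative of the same bicycle | C1[C@H]2/C(=C/C[C@H]5[C@@H](C)CC[C@H]6C(C)(C)[C@@H](O[Si](C)(C)C(C)(C)C)CC[C@]56C)CCC[C@@]2(C)C(=O)[C@@H]3O[C@H]13 | intermediate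
23 | allylic alcohol: 5′-en-7′β-ol of the same bicycle | C1[C@H]2/C(=C/C[C@H]3[C@@H](C)CC[C@H]4C(C)(C)[C@@H](O[Si](C)(C)C(C)(C)C)CC[C@]34C)CCC[C@@]2(C)C=C[C@@H]1O | intermediate
24 | enone: 7′-oxo-5′-ene of the same bicycle | C1[C@H]2/C(=C/C[C@H]3[C@@H](C)CC[C@H]4C(C)(C)[C@@H](O[Si](C)(C)C(C)(C)C)CC[C@]34C)CCC[C@@]2(C)C=CC1=O | intermediate
25 | methylated enone: 8′β-methyl-7′-oxo-5′-ene | C[C@@H]1[C@H]2/C(=C/C[C@H]3[C@@H](C)CC[C@H]4C(C)(C)[C@@H](O[Si](C)(C)C(C)(C)C)CC[C@]34C)CCC[C@@]2(C)C=CC1=O | intermediate
26 | tertiary allylic alcohol: 7′α-hydroxy-7′β,8′β-dimethyl-5′-ene | C[C@@H]1[C@H]2/C(=C/C[C@H]3[C@@H](C)CC[C@H]4C(C)(C)[C@@H](O[Si](C)(C)C(C)(C)C)CC[C@]34C)CCC[C@@]2(C)C=C[C@@]1(C)O | intermediate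
27 | 3-O-TBS ether of the target | C[C@@H]1[C@H]2/C(=C/C[C@H]3[C@@H](C)CC[C@H]4C(C)(C)[C@@H](O[Si](C)(C)C(C)(C)C)CC[C@]34C)CCC[C@@]2(C)CC[C@@]1(C)O | intermediate
28 | target, (3S,5R,8S,9S,10R,12E,4a′S,7′R,8′R,8a′R) in the locants above | C[C@@H]1[C@H]2/C(=C/C[C@H]3[C@@H](C)CC[C@H]4C(C)(C)[C@@H](O)CC[C@]34C)CCC[C@@]2(C)CC[C@@]1(C)O | target

Total step count: 21. Longest linear sequence: 17 steps (steps 1 to 6, then 11 to 21).

Steps most likely to fail

1. Step 14 (Proposed new method). Enolisation towards C-4a′ may be too slow, so that intermolecular reactions of the iminium ion take over. The dienyl iminium ion may be deprotonated at C-11 or C-2′ (trienamine formation), with loss of alkene geometry or oligomerisation. Facial control, the cis fusion or the 1,4-regiochemistry may be incomplete. Fallback with known chemistry, from 16 to 24: a Horner–Wadsworth–Emmons reaction of keto enal 16 with triethyl phosphonoacetate (LiCl, DBU, MeCN) would give the ethyl (2E,4E)-keto dienoate F1. Condensation of its ketone with enantiopure 1-phenylethylamine (toluene, 4 Å sieves, then 60 °C) would bring about the known intramolecular Michael addition through the more substituted secondary enamine, in a compact transition state that passes the N–H hydrogen to the α-carbon; aqueous acetic acid would then release the cyclohexane keto ester F2 (whichever enantiomer of the amine proved to deliver the drawn configuration would be used). t-BuOK in THF would close ring D by Claisen condensation to the bicyclic 1,3-diketone F3. MeOH/TsOH would give the vinylogous methyl ester F4 with the methoxy group on the less hindered C-7′. LiAlH4 followed by dilute HCl would give enone 24, where the route is rejoined.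

2. Step 13. The product dienal may be olefinated a second time by the ylide, and E selectivity may be incomplete. Fallback, from 15 to 18: before the alkene oxidation, a Horner–Wadsworth–Emmons reaction of enal 15 with triethyl phosphonoacetate (NaH, THF) would give the dienoate F5; i-Bu2AlH (CH2Cl2, −78 °C) would give the dienol F6 and MnO2 the dienal F7; the PdCl2/CuCl/O2 oxidation of step 12, applied to F7, would then give keto dienal 18.

3. Step 16. Hydrazone formation at the hindered C-5′ ketone, which sits next to the quaternary C-4a′, may be slow, and hydrazine may instead open the epoxide. Fallback, from 22 to 23: SmI2 (THF/MeOH, −78 °C) would open the epoxide at C-6′ to ketol 20; TsNHNH2 (MeOH, 20 °C) would give the tosylhydrazone F8; a Shapiro reaction (n-BuLi, THF, −78 to 0 °C, then water) would give allylic alcohol 23.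

Further compounds
F1 | step 14 | ethyl (2E,4E)-6-Dec-4-[(4R)-4-methyl-5-oxohexyl]hexa-2,4-dienoate | CCOC(=O)/C=C/C(=C/C[C@H]1[C@@H](C)CC[C@H]2C(C)(C)[C@@H](O[Si](C)(C)C(C)(C)C)CC[C@]12C)CCC[C@@H](C)C(C)=O
F2 | step 14 | keto ester with ring C closed: ethyl ester analogue of 19 (CH2CO2Et arm at C-8a′, same configuration) | CCOC(=O)C[C@H]1/C(=C/C[C@H]2[C@@H](C)CC[C@H]3C(C)(C)[C@@H](O[Si](C)(C)C(C)(C)C)CC[C@]23C)CCC[C@@]1(C)C(C)=O
F3 | step 14 | cis-fused bicyclic 5′,7′-dione | C1[C@H]2/C(=C/C[C@H]3[C@@H](C)CC[C@H]4C(C)(C)[C@@H](O[Si](C)(C)C(C)(C)C)CC[C@]34C)CCC[C@@]2(C)C(=O)CC1=O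
F4 | step 14 | vinylogous methyl ester: 7′-methoxy-6′-en-5′-one | C1[C@H]2/C(=C/C[C@H]3[C@@H](C)CC[C@H]4C(C)(C)[C@@H](O[Si](C)(C)C(C)(C)C)CC[C@]34C)CCC[C@@]2(C)C(=O)C=C1OC
F5 | step 13 | ethyl (2E,4E)-6-Dec-4-[(4R)-4-methylhex-5-en-1-yl]hexa-2,4-dienoate | CCOC(=O)/C=C/C(=C/C[C@H]1[C@@H](C)CC[C@H]2C(C)(C)[C@@H](O[Si](C)(C)C(C)(C)C)CC[C@]12C)CCC[C@@H](C)C=C
F6 | step 13 | (2E,4E)-6-Dec-4-[(4R)-4-methylhex-5-en-1-yl]hexa-2,4-dien-1-ol | OC/C=C/C(=C/C[C@H]1[C@@H](C)CC[C@H]2C(C)(C)[C@@H](O[Si](C)(C)C(C)(C)C)CC[C@]12C)CCC[C@@H](C)C=C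
F7 | step 13 | (2E,4E)-6-Dec-4-[(4R)-4-methylhex-5-en-1-yl]hexa-2,4-dienal | O=C/C=C/C(=C/C[C@H]1[C@@H](C)CC[C@H]2C(C)(C)[C@@H](O[Si](C)(C)C(C)(C)C)CC[C@]12C)CCC[C@@H](C)C=C
F8 | step 16 | tosylhydrazone of ketol 20 at C-5′ | C1[C@H]2/C(=C/C[C@H]3[C@@H](C)CC[C@H]4C(C)(C)[C@@H](O[Si](C)(C)C(C)(C)C)CC[C@]34C)CCC[C@@]2(C)C(=NNS(=O)(=O)c5ccc(C)cc5)C[C@@H]1O
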